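A direct plan would build ring A last, by a Diels–Alder benzannulation of the 1,1-dimethoxy-3-silyloxy diene A1 with the terminal ynone A2, giving aryl ketone A3 with the OMe, prenyl and silyloxy groups in place.
A2 would come from aldehyde A4 (aqueous C-prenylation of 4-hydroxybenzaldehyde A5) by aldol addition of an alkynyl methyl ketone, silylation and alkyne desilylation; A3 would then be desilylated, oxidised to the dione and deprotected.
Weak point 1, the benzannulation: a fully substituted ketene acetal terminus would have to bond next to the acyl group of a polymerisation-prone ynone at 80 °C, after a four-step linear run-up to A1 through an orthoester and a ketene acetal, so the main risk would sit where both long branches meet.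
Weak point 2, the phenoxide C-prenylation to A4: O- against C-alkylation and over-alkylation would not be under control, at the start of the longest branch.
Weak point 3, the aldol/silylation/desilylation/oxidation stretch: the tether would be carried at the carbinol level under three different silyl groups, and about six operations would form no bond of the skeleton.

**Retrosynthetic overview**
The tether is cut on both sides of C1, the carbonyl carbon bonded to ring A. Ring A arrives as aryl bromide 5, C1 as carbon monoxide 13, and C2–C3 with ring B as methyl ketone 12. One palladium-catalysed three-component coupling forms the ring A C1(aryl)–C(=O) bond and the C(=O)–C2H2 bond and gives the 1,3-dione directly.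
No ring is constructed: both benzene rings come from commercial phenols and are only decorated (ring A in 2 steps, ring B in 4 in parallel), followed by the union and one deprotection.
The prenyl at ring A C3, between C2–OMe and C4–O, is set by directed metalation between the two oxygens, with MOM as director and protecting group at once. The prenyl at ring B C3 is set by [3,3] rearrangement, so no phenoxide C-alkylation is needed.
The tether is never carried at the carbinol level, so aldol, silyl shuffling and oxidation disappear.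

Key step: step 7

Remark: the target has no stereocentre; the 1,3-dione is written as the diketo form and should exist largely as its chelated enol, which is the same compound.

**Route**

Step 1
Reactants: 1 4-bromo-3-methoxyphenol
Product: 2 1-bromo-2-methoxy-4-(methoxymethoxy)benzene
Conditions: MOMCl, i-Pr2NEt, CH2Cl2, 0 → 25 °C
Reagents that add atoms: chloromethyl methyl ether, COCCl
Why: O-Alkylation of the phenol with a chloromethyl ether under amine base installs the MOM acetal, which serves as the directing group of step 2 and as the phenol protection through step 7.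

Step 2
Reactants: 2 1-bromo-2-methoxy-4-(methoxymethoxy)benzene; 3 1-bromo-3-methylbut-2-ene
Product: 5 1-bromo-2-methoxy-4-(methoxymethoxy)-3-(3-methylbut-2-en-1-yl)benzene, via [3-bromo-2-methoxy-6-(methoxymethoxy)phenyl]lithium 4 (not isolated)
Conditions: LiTMP (lithium 2,2,6,6-tetramethylpiperidide, 1.2 equiv), THF, −78 °C; then CuBr·SMe2 (10 mol %), 3, −78 → 0 °C
Reagents that add atoms: none
Why: Directed ortho metalation: C3–H lies between the OMe and OMOM groups and is the most acidic, doubly coordinated site, the hindered amide base should deprotonate there without touching the C–Br bond, and copper-catalysed allylation of the aryllithium with the primary bromide should give the linear prenyl group.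

Step 3
Reactants: 6 1-(4-hydroxyphenyl)ethan-1-one; 7 3-chloro-3-methylbut-1-yne
Product: 8 1-{4-[(2-methylbut-3-yn-2-yl)oxy]phenyl}ethan-1-one
Conditions: DBU, CuCl2·2H2O (1 mol %), MeCN, 0 → 25 °C
Reagents that add atoms: none
Why: Copper-catalysed propargylic substitution of a tertiary propargyl chloride by a phenoxide is the standard entry to aryl 1,1-dimethylpropargyl ethers and runs cold enough that the methyl ketone does not condense.

Step 4
Reactants: 8 1-{4-[(2-methylbut-3-yn-2-yl)oxy]phenyl}ethan-1-one
Product: 9 1-{4-[(2-methylbut-3-en-2-yl)oxy]phenyl}ethan-1-one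
Conditions: H2 (1 atm), Pd/CaCO3 poisoned with Pb(OAc)2 (Lindlar catalyst), quinoline, EtOAc, 25 °C
Reagents that add atoms: none
Why: Lindlar semihydrogenation should stop the terminal alkyne at the alkene and leave the aryl ketone and the tertiary allylic C–O bond intact.

Step 5
Reactants: 9 1-{4-[(2-methylbut-3-en-2-yl)oxy]phenyl}ethan-1-one
Product: 11 1-[4-hydroxy-3-(3-methylbut-2-en-1-yl)phenyl]ethan-1-one, via rac-4-acetyl-6-(3-methylbut-2-en-1-yl)cyclohexa-2,4-dien-1-one 10 (not isolated)
Conditions: PhNEt2, 130 °C
Reagents that add atoms: none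
Why: Aromatic Claisen rearrangement: the [3,3] shift of the 1,1-dimethylallyl ether delivers the linear prenyl group to one of the two equivalent ortho carbons, the dienone tautomerises to the phenol, and the amine solvent suppresses acid-catalysed chroman formation.

Step 6
Reactants: 11 1-[4-hydroxy-3-(3-methylbut-2-en-1-yl)phenyl]ethan-1-one
Product: 12 1-[4-(methoxymethoxy)-3-(3-methylbut-2-en-1-yl)phenyl]ethan-1-one
Conditions: MOMCl, i-Pr2NEt, CH2Cl2, 0 → 25 °C
Reagents that add atoms: chloromethyl methyl ether, COCCl
Why: O-Alkylation of the phenol masks the only group that would intercept the aroylpalladium intermediate of step 7 as an aryl ester, with the same acetal as on ring A so that one final operation frees both phenols.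

Step 7
Reactants: 5 1-bromo-2-methoxy-4-(methoxymethoxy)-3-(3-methylbut-2-en-1-yl)benzene; 13 carbon monoxide; 12 1-[4-(methoxymethoxy)-3-(3-methylbut-2-en-1-yl)phenyl]ethan-1-one
Product: 14 1-[2-methoxy-4-(methoxymethoxy)-3-(3-methylbut-2-en-1-yl)phenyl]-3-[4-(methoxymethoxy)-3-(3-methylbut-2-en-1-yl)phenyl]propane-1,3-dione
Conditions: Pd(dba)2 (5 mol %), Xantphos (5 mol %), MgCl2 (2 equiv), Et3N (3 equiv), CO (1 atm), 1,4-dioxane, 90 °C; aq. citric acid work-up
Reagents that add atoms: none
Why: Oxidative addition of bromide 5 to zerovalent palladium and CO insertion give the ring A aroylpalladium bromide; MgCl2/Et3N soft-enolises ketone 12, the magnesium enolate displaces bromide on palladium, and C–C reductive elimination releases the 1,3-dione, which is held as its magnesium chelate. The closest known reaction type is the palladium-catalysed carbonylative α-arylation of aryl methyl ketones with aryl halides and CO, which makes dibenzoylmethanes in one step. No ring is closed and no stereocentre is formed; the step forms the ring A C1–C(=O) bond and the C(=O)–CH2 bond and so delivers the whole three-carbon tether at the dione oxidation level. It needs CO insertion to outrun direct α-arylation, which the CO atmosphere and the wide-bite-angle diphosphine should secure, and C- over O-acylation and mono-acylation, which the magnesium enolate and the chelated, poorly nucleophilic diketonate product should secure. It also needs chemoselectivity over the two prenyl alkenes, which are trisubstituted and unactivated, and in 5 the prenyl group is meta to the C–Pd bond, so no acylpalladation ring can form. Both MOM ethers should be inert to the amine-buffered, weakly Lewis acidic medium.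

Step 8
Reactants: 14 1-[2-methoxy-4-(methoxymethoxy)-3-(3-methylbut-2-en-1-yl)phenyl]-3-[4-(methoxymethoxy)-3-(3-methylbut-2-en-1-yl)phenyl]propane-1,3-dione
Product: 15 1-[4-hydroxy-2-methoxy-3-(3-methylbut-2-en-1-yl)phenyl]-3-[4-hydroxy-3-(3-methylbut-2-en-1-yl)phenyl]propane-1,3-dione (CNP0167758.0)
Conditions: HCl (cat.), MeOH, 25 → 40 °C
Reagents that add atoms: none
Why: Acid-catalysed transacetalisation of the two aryl methoxymethyl ethers with methanol needs only dilute acid near room temperature, under which the ortho-prenylphenols and the chelated enol of the dione should persist.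

**Compound list**
1 | 4-bromo-3-methoxyphenol | COc1cc(O)ccc1Br | starting material
2 | 1-bromo-2-methoxy-4-(methoxymethoxy)benzene | COCOc1ccc(Br)c(OC)c1 | intermediate
3 | 1-bromo-3-methylbut-2-ene (prenyl bromide) | CC(C)=CCBr | starting material
4 | [3-bromo-2-methoxy-6-(methoxymethoxy)phenyl]lithium | [Li]c1c(OC)c(Br)ccc1OCOC | intermediate (not isolated)
5 | 1-bromo-2-methoxy-4-(methoxymethoxy)-3-(3-methylbut-2-en-1-yl)benzene | COCOc1ccc(Br)c(OC)c1CC=C(C)C | intermediate
6 | 1-(4-hydroxyphenyl)ethan-1-one | CC(=O)c1ccc(O)cc1 | starting material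
7 | 3-chloro-3-methylbut-1-yne | C#CC(C)(C)Cl | starting material
8 | 1-{4-[(2-methylbut-3-yn-2-yl)oxy]phenyl}ethan-1-one | CC(=O)c1ccc(OC(C)(C)C#C)cc1 | intermediate
9 | 1-{4-[(2-methylbut-3-en-2-yl)oxy]phenyl}ethan-1-one | CC(=O)c1ccc(OC(C)(C)C=C)cc1 | intermediate
10 | rac-4-acetyl-6-(3-methylbut-2-en-1-yl)cyclohexa-2,4-dien-1-one | CC(=O)C1=CC(CC=C(C)C)C(=O)C=C1 | intermediate (not isolated)
11 | 1-[4-hydroxy-3-(3-methylbut-2-en-1-yl)phenyl]ethan-1-one | CC(=O)c1ccc(O)c(CC=C(C)C)c1 | intermediate
12 | 1-[4-(methoxymethoxy)-3-(3-methylbut-2-en-1-yl)phenyl]ethan-1-one | CC(=O)c1ccc(OCOC)c(CC=C(C)C)c1 | intermediate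
13 | carbon monoxide | [C-]#[O+] | starting material
14 | 1-[2-methoxy-4-(methoxymethoxy)-3-(3-methylbut-2-en-1-yl)phenyl]-3-[4-(methoxymethoxy)-3-(3-methylbut-2-en-1-yl)phenyl]propane-1,3-dione | COCOc1ccc(C(=O)CC(=O)c2ccc(OCOC)c(CC=C(C)C)c2)c(OC)c1CC=C(C)C | intermediate
15 | 1-[4-hydroxy-2-methoxy-3-(3-methylbut-2-en-1-yl)phenyl]-3-[4-hydroxy-3-(3-methylbut-2-en-1-yl)phenyl]propane-1,3-dione | COc1c(C(=O)CC(=O)c2ccc(O)c(CC=C(C)C)c2)ccc(O)c1CC=C(C)C | target

**Count and risks**
Total step count: 8. Longest linear sequence: 6 (steps 3 to 8, from 1-(4-hydroxyphenyl)ethan-1-one).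

Steps most likely to fail:

1. Step 7. Oxidative addition of the electron-rich, ortho-alkoxy bromide may be slow under CO, and direct α-arylation without CO insertion or hydrodebromination may take over. Fallback, setting out from 5 and returning at 14: bromine–lithium exchange (n-BuLi, THF, −78 °C) would give [2-methoxy-4-(methoxymethoxy)-3-(3-methylbut-2-en-1-yl)phenyl]lithium F1, and inverse addition to excess methyl chloroformate would give methyl 2-methoxy-4-(methoxymethoxy)-3-(3-methylbut-2-en-1-yl)benzoate F2. A crossed Claisen condensation of F2 with the lithium enolate of 12 (LiN(SiMe3)2, THF, 0 → 40 °C) would then give 14.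

2. Step 2. Deprotonation beside the C–Br bond may be followed by bromine migration or aryne formation, and the allylation may proceed with allylic transposition. Fallback, setting out from 7 and returning at 14, in which the ring A prenyl is set by a chelation-controlled [3,3] rearrangement instead of an anion alkylation:
   - Commercial methyl 2,4-dihydroxybenzoate F3 would be O-alkylated with 7 at the free 4-OH (DBU, CuCl2·2H2O) to methyl 2-hydroxy-4-[(2-methylbut-3-yn-2-yl)oxy]benzoate F4.
   - Semihydrogenation as in step 4 would give methyl 2-hydroxy-4-[(2-methylbut-3-en-2-yl)oxy]benzoate F5.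
   - Heating in PhNEt2 would rearrange F5 through rac-methyl 2-hydroxy-3-(3-methylbut-2-en-1-yl)-4-oxocyclohexa-1,5-diene-1-carboxylate F6 to methyl 2,4-dihydroxy-3-(3-methylbut-2-en-1-yl)benzoate F7, the hydrogen-bonded salicylate directing the shift to C3.
   - MOMCl/i-Pr2NEt at the free 4-OH would give methyl 2-hydroxy-4-(methoxymethoxy)-3-(3-methylbut-2-en-1-yl)benzoate F8.
   - MeI/K2CO3 in DMF would give methyl 2-methoxy-4-(methoxymethoxy)-3-(3-methylbut-2-en-1-yl)benzoate F2, which would be condensed with 12 as above to give 14.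

3. Step 8. The acid may close the liberated phenols onto their ortho-prenyl alkenes (chroman formation) or add methanol or HCl to the alkenes before both acetals are cleaved. Fallback, setting out from 1 and 11 and returning at 15, with fluoride-labile acetals so that no acid is used at the end:
   - 1 with 2-(trimethylsilyl)ethoxymethyl chloride and i-Pr2NEt would give {2-[(4-bromo-3-methoxyphenoxy)methoxy]ethyl}trimethylsilane F9.
   - Metalation as in step 2 would give [3-bromo-2-methoxy-6-{[2-(trimethylsilyl)ethoxy]methoxy}phenyl]lithium F10, and prenylation with 3 would give {2-{[4-bromo-3-methoxy-2-(3-methylbut-2-en-1-yl)phenoxy]methoxy}ethyl}trimethylsilane F11.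
   - 11 would be protected likewise as 1-[3-(3-methylbut-2-en-1-yl)-4-{[2-(trimethylsilyl)ethoxy]methoxy}phenyl]ethan-1-one F12.
   - The carbonylative coupling of F11, 13 and F12 under the conditions of step 7 would give 1-[2-methoxy-3-(3-methylbut-2-en-1-yl)-4-{[2-(trimethylsilyl)ethoxy]methoxy}phenyl]-3-[3-(3-methylbut-2-en-1-yl)-4-{[2-(trimethylsilyl)ethoxy]methoxy}phenyl]propane-1,3-dione F13.
   - Bu4NF in DMPU at 60 °C would then release 15 under basic, non-acidic conditions.

**Further compounds**
F1 | step 7 | [2-methoxy-4-(methoxymethoxy)-3-(3-methylbut-2-en-1-yl)phenyl]lithium | [Li]c1ccc(OCOC)c(CC=C(C)C)c1OC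
F2 | step 7 | methyl 2-methoxy-4-(methoxymethoxy)-3-(3-methylbut-2-en-1-yl)benzoate | COCOc1ccc(C(=O)OC)c(OC)c1CC=C(C)C
F3 | step 2 | methyl 2,4-dihydroxybenzoate (commercial) | COC(=O)c1ccc(O)cc1O
F4 | step 2 | methyl 2-hydroxy-4-[(2-methylbut-3-yn-2-yl)oxy]benzoate | COC(=O)c1ccc(OC(C)(C)C#C)cc1O
F5 | step 2 | methyl 2-hydroxy-4-[(2-methylbut-3-en-2-yl)oxy]benzoate | COC(=O)c1ccc(OC(C)(C)C=C)cc1O
F6 | step 2 | rac-methyl 2-hydroxy-3-(3-methylbut-2-en-1-yl)-4-oxocyclohexa-1,5-diene-1-carboxylate | COC(=O)C1=C(O)C(CC=C(C)C)C(=O)C=C1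
F7 | step 2 | methyl 2,4-dihydroxy-3-(3-methylbut-2-en-1-yl)benzoate | COC(=O)c1ccc(O)c(CC=C(C)C)c1O
F8 | step 2 | methyl 2-hydroxy-4-(methoxymethoxy)-3-(3-methylbut-2-en-1-yl)benzoate | COCOc1ccc(C(=O)OC)c(O)c1CC=C(C)C
F9 | step 8 | {2-[(4-bromo-3-methoxyphenoxy)methoxy]ethyl}trimethylsilane | COc1cc(OCOCC[Si](C)(C)C)ccc1Br
F10 | step 8 | [3-bromo-2-methoxy-6-{[2-(trimethylsilyl)ethoxy]methoxy}phenyl]lithium | [Li]c1c(OC)c(Br)ccc1OCOCC[Si](C)(C)C
F11 | step 8 | {2-{[4-bromo-3-methoxy-2-(3-methylbut-2-en-1-yl)phenoxy]methoxy}ethyl}trimethylsilane | COc1c(Br)ccc(OCOCC[Si](C)(C)C)c1CC=C(C)C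
F12 | step 8 | 1-[3-(3-methylbut-2-en-1-yl)-4-{[2-(trimethylsilyl)ethoxy]methoxy}phenyl]ethan-1-one | CC(=O)c1ccc(OCOCC[Si](C)(C)C)c(CC=C(C)C)c1
F13 | step 8 | 1-[2-methoxy-3-(3-methylbut-2-en-1-yl)-4-{[2-(trimethylsilyl)ethoxy]methoxy}phenyl]-3-[3-(3-methylbut-2-en-1-yl)-4-{[2-(trimethylsilyl)ethoxy]methoxy}phenyl]propane-1,3-dione | COc1c(C(=O)CC(=O)c2ccc(OCOCC[Si](C)(C)C)c(CC=C(C)C)c2)ccc(OCOCC[Si](C)(C)C)c1CC=C(C)C
A1 | direct plan | tert-butyl{[4,4-dimethoxy-3-(3-methylbut-2-en-1-yl)buta-1,3-dien-2-yl]oxy}dimethylsilane | C=C(O[Si](C)(C)C(C)(C)C)C(CC=C(C)C)=C(OC)OC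
A2 | direct plan | rac-5-{3-(3-methylbut-2-en-1-yl)-4-[(triisopropylsilyl)oxy]phenyl}-5-[(triethylsilyl)oxy]pent-1-yn-3-one | C#CC(=O)CC(O[Si](CC)(CC)CC)c1ccc(O[Si](C(C)C)(C(C)C)C(C)C)c(CC=C(C)C)c1
A3 | direct plan | rac-1-{4-[(tert-butyldimethylsilyl)oxy]-2-methoxy-3-(3-methylbut-2-en-1-yl)phenyl}-3-{3-(3-methylbut-2-en-1-yl)-4-[(triisopropylsilyl)oxy]phenyl}-3-[(triethylsilyl)oxy]propan-1-one | COc1c(C(=O)CC(O[Si](CC)(CC)CC)c2ccc(O[Si](C(C)C)(C(C)C)C(C)C)c(CC=C(C)C)c2)ccc(O[Si](C)(C)C(C)(C)C)c1CC=C(C)C
A4 | direct plan | 4-hydroxy-3-(3-methylbut-2-en-1-yl)benzaldehyde | O=Cc1ccc(O)c(CC=C(C)C)c1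
A5 | direct plan | 4-hydroxybenzaldehyde | O=Cc1ccc(O)cc1
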